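**Plan**

- Retrosynthesis: the allylic acetate and the free phenols are late adjustments (OAc for OTBS, ring C–H for C–CO2Me). The benzene ring is then opened at the bond between the ester-bearing and the chain-bearing ring carbons, which is C2–C7 of a linear 3,5,7-trioxo ester.
- Enabling feature: the 5-alkylresorcinol ring has oxygen on C1 and C3 and the C15 chain on C5. This 1,3,5-pattern is that of a folded tetraketide: the C3 and C5 carbonyls become the phenols and the C7 carbonyl carbon becomes the chain-bearing ring carbon.
- The tetraketide is cut at C6–C7 (acylation of the trianion of methyl 3,5-dioxohexanoate by a C16 ester). The C16 ester is cut at its C9=C10 Z-alkene (Wittig reaction of a C9 ylide with a C7 α-silyloxy aldehyde).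
- Forward: aldehyde and phosphonium salt are joined to the Z-alkene, the chain is extended by C6–C7 acylation, and the only ring (the benzene ring) closes in step 7. Decarboxylation, desilylation, peracetylation and selective aryl-acetate cleavage follow.
- Stereochemistry: the single stereocentre (R) is bought with (R)-oct-1-en-3-ol and never becomes a reacting centre. The Z geometry comes from a kinetically controlled, lithium-free Wittig reaction.

Key step: step 7

Remark: methyl 3,5-dioxohexanoate (10) is assumed to be purchasable (it is otherwise one step from dehydroacetic acid). Polycarbonyl compounds are drawn as keto tautomers although they are largely enolised. The new ring sp3 centres of ozonide 3 and aldol adduct 13 are uncontrolled and are lost within the same step.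

**Route**

Step 1
Reactants: 1 (3R)-oct-1-en-3-ol
Product: 2 tert-butyldimethyl[(3R)-oct-1-en-3-yloxy]silane
Conditions: TBSCl, imidazole, DMF, 0 °C → rt
Reagents that add atoms: tert-butyldimethylsilyl chloride, CC(C)(C)[Si](C)(C)Cl
Why: Imidazole-promoted silylation of a secondary allylic alcohol should proceed at oxygen only, so the carbinol configuration is retained.

Step 2
Reactants: 2 tert-butyldimethyl[(3R)-oct-1-en-3-yloxy]silane
Product: 4 (2R)-2-(tert-butyldimethylsilyloxy)heptanal, via secondary ozonide 3 (not isolated)
Conditions: O3, CH2Cl2, −78 °C; then PPh3, −78 °C → rt; rapid filtration through silica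
Reagents that add atoms: ozone, [O-][O+]=O
Why: Ozonolysis of the terminal vinyl group (Criegee mechanism) with reductive work-up should excise only the =CH2 carbon under neutral conditions, so the α-silyloxy stereocentre is not enolised.

Step 3
Reactants: 5 9-bromononanoic acid
Product: 6 methyl 9-bromononanoate
Conditions: MeOH, H2SO4 (cat.), reflux
Reagents that add atoms: methanol, CO
Why: Fischer esterification in excess methanol should go to completion, and the primary bromide is inert to acidic methanol.

Step 4
Reactants: 6 methyl 9-bromononanoate
Product: 7 (9-methoxy-9-oxononyl)triphenylphosphonium bromide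
Conditions: PPh3, MeCN, reflux
Reagents that add atoms: triphenylphosphine, c1ccc(cc1)P(c1ccccc1)c1ccccc1
Why: SN2 quaternisation of triphenylphosphine by an unhindered primary bromide is a standard entry to Wittig salts, and the ester does not interfere.

Step 5
Reactants: 7 (9-methoxy-9-oxononyl)triphenylphosphonium bromide; 4 (2R)-2-(tert-butyldimethylsilyloxy)heptanal
Product: 9 methyl (9Z,11R)-11-(tert-butyldimethylsilyloxy)hexadec-9-enoate, via phosphorus ylide 8 (not isolated)
Conditions: 7 (1.15 equiv), NaHMDS (1.1 equiv), THF, −78 → 0 °C; then 4, −78 °C → rt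
Reagents that add atoms: none
Why: A lithium-free Wittig reaction of a non-stabilised ylide should give the Z-alkene through the kinetically formed cis-oxaphosphetane, and the low temperature and absence of free base should keep the α-silyloxy aldehyde from enolising, so the R centre is carried over.

Step 6
Reactants: 10 methyl 3,5-dioxohexanoate; 9 methyl (9Z,11R)-11-(tert-butyldimethylsilyloxy)hexadec-9-enoate
Product: 12 methyl (15Z,17R)-17-(tert-butyldimethylsilyloxy)-3,5,7-trioxodocos-15-enoate, via trilithium trianion 11 (not isolated)
Conditions: 10 (2.5 equiv), LDA (7.7 equiv), THF, −78 → 0 °C; then 9 (1 equiv), −78 → 0 °C; cold aq. AcOH (pH 5–6); excess 10 removed under high vacuum, crude 12 used directly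
Reagents that add atoms: none
Why: Threefold deprotonation of 10 (C4, C2, then the C6 methyl) gives a trianion whose least stabilised terminal carbanion should attack the ester carbonyl of 9 (crossed Claisen-type acylation of a polyanion at its terminus), while the excess trianion absorbs the acidic proton of the new 1,3-diketone.

Step 7
Reactants: 12 methyl (15Z,17R)-17-(tert-butyldimethylsilyloxy)-3,5,7-trioxodocos-15-enoate
Product: 14 methyl 2,4-dihydroxy-6-[(8Z,10R)-10-(tert-butyldimethylsilyloxy)pentadec-8-enyl]benzoate, via cyclic aldol adduct 13 (not isolated)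
Conditions: aq. KOH (0.5 M), THF, 0 °C → rt, under argon; then AcOH to pH 5
Reagents that add atoms: none
Why: Hydroxide converts 12 into its polyenolate, and the C2 carbanion (between the C1 ester and the C3 ketone) should add to the C7 ketone in an intramolecular aldol reaction that forms the C2–C7 bond and gives carbinol 13. The six-membered carbocycle closes in a 6-(enolendo)-exo-trig mode, which is stereoelectronically favoured. E1cB loss of the tertiary hydroxyl and enolisation of the C3 and C5 carbonyls then give the benzene ring, which makes the sequence irreversible. The closest known reaction type is the base-mediated biomimetic aldol aromatisation of 3,5,7-trioxoalkanoates to β-resorcylates, the laboratory counterpart of the fold used by alkylresorcinol-forming type III polyketide synthases. No stereocentre is created in 14: the two sp3 ring centres of 13 are erased on aromatisation, and the remote silyloxy carbinol, the isolated Z-alkene and the silyl ether are inert to cold aqueous base. The selectivity needed is C2→C7 aldol closure over C6→C1 Claisen closure (acylphloroglucinol) and over enol lactonisation (4-hydroxy-2-pyranone); in water without a chelating metal such as Mg2+ the enolate-deactivated ester is a poor acceptor, whereas the terminal C7 ketone is the most electrophilic carbonyl.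

Step 8
Reactants: 14 methyl 2,4-dihydroxy-6-[(8Z,10R)-10-(tert-butyldimethylsilyloxy)pentadec-8-enyl]benzoate
Product: 16 5-[(8Z,10R)-10-(tert-butyldimethylsilyloxy)pentadec-8-enyl]benzene-1,3-diol, via beta-resorcylic acid 15 (not isolated)
Conditions: KOH, MeOH/H2O, reflux, degassed, under argon; then AcOH to pH 5, 60 °C
Reagents that add atoms: none
Why: Saponification of the salicylate-type ester followed by protodecarboxylation of the 2,4-dihydroxybenzoic acid (ipso protonation assisted by the ortho and para hydroxyls) is the standard way from β-resorcylates to 5-alkylresorcinols, and a secondary alkyl TBS ether should tolerate hot hydroxide.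

Step 9
Reactants: 16 5-[(8Z,10R)-10-(tert-butyldimethylsilyloxy)pentadec-8-enyl]benzene-1,3-diol
Product: 17 5-[(8Z,10R)-10-hydroxypentadec-8-enyl]benzene-1,3-diol
Conditions: HF·pyridine, pyridine, THF, 0 °C → rt
Reagents that add atoms: none
Why: Fluoride-driven Si–O cleavage under pyridine-buffered conditions should free the allylic alcohol without ionising it, so configuration and Z geometry are kept.

Step 10
Reactants: 17 5-[(8Z,10R)-10-hydroxypentadec-8-enyl]benzene-1,3-diol
Product: 18 5-[(8Z,10R)-10-acetoxypentadec-8-enyl]-1,3-phenylene diacetate
Conditions: Ac2O, pyridine, DMAP (cat.), CH2Cl2, 0 °C → rt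
Reagents that add atoms: acetic anhydride, CC(=O)OC(C)=O
Why: DMAP-catalysed acylation should esterify all three hydroxyls at oxygen with retention at the carbinol carbon.

Step 11
Reactants: 18 5-[(8Z,10R)-10-acetoxypentadec-8-enyl]-1,3-phenylene diacetate
Product: 19 (6R,7Z)-15-(3,5-dihydroxyphenyl)pentadec-7-en-6-yl acetate
Conditions: NH4OAc, MeOH/H2O (4:1), rt
Reagents that add atoms: none
Why: Chemoselective solvolysis of aryl acetates under near-neutral ammonium acetate catalysis should remove only the two phenolic esters, because phenoxide is a far better leaving group than a secondary alkoxide.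

**Compound list**

1 | (3R)-oct-1-en-3-ol | CCCCC[C@H](C=C)O | starting material
2 | tert-butyldimethyl[(3R)-oct-1-en-3-yloxy]silane | CCCCC[C@H](C=C)O[Si](C)(C)C(C)(C)C | intermediate
3 | 3-[(1R)-1-(tert-butyldimethylsilyloxy)hexyl]-1,2,4-trioxolane (secondary ozonide, mixture at the ring carbon) | CCCCC[C@H](C1OCOO1)O[Si](C)(C)C(C)(C)C | intermediate
4 | (2R)-2-(tert-butyldimethylsilyloxy)heptanal | CCCCC[C@H](C=O)O[Si](C)(C)C(C)(C)C | intermediate
5 | 9-bromononanoic acid | OC(=O)CCCCCCCCBr | starting material
6 | methyl 9-bromononanoate | COC(=O)CCCCCCCCBr | intermediate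
7 | (9-methoxy-9-oxononyl)triphenylphosphonium bromide | COC(=O)CCCCCCCC[P+](c1ccccc1)(c1ccccc1)c1ccccc1.[Br-] | intermediate
8 | methyl 9-(triphenyl-λ5-phosphanylidene)nonanoate (ylide) | COC(=O)CCCCCCCC=P(c1ccccc1)(c1ccccc1)c1ccccc1 | intermediate
9 | methyl (9Z,11R)-11-(tert-butyldimethylsilyloxy)hexadec-9-enoate | CCCCC[C@H](/C=C\CCCCCCCC(=O)OC)O[Si](C)(C)C(C)(C)C | intermediate
10 | methyl 3,5-dioxohexanoate | CC(=O)CC(=O)CC(=O)OC | starting material
11 | trilithium 1-methoxyhexa-1,3,5-triene-1,3,5-triolate (2,4,6-trianion of 10) | [Li+].[Li+].[Li+].C=C([O-])C=C([O-])C=C([O-])OC | intermediate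
12 | methyl (15Z,17R)-17-(tert-butyldimethylsilyloxy)-3,5,7-trioxodocos-15-enoate | CCCCC[C@H](/C=C\CCCCCCCC(=O)CC(=O)CC(=O)CC(=O)OC)O[Si](C)(C)C(C)(C)C | intermediate
13 | methyl 2-hydroxy-2-[(8Z,10R)-10-(tert-butyldimethylsilyloxy)pentadec-8-enyl]-4,6-dioxocyclohexane-1-carboxylate (ring centres undefined) | CCCCC[C@H](/C=C\CCCCCCCC1(O)CC(=O)CC(=O)C1C(=O)OC)O[Si](C)(C)C(C)(C)C | intermediate
14 | methyl 2,4-dihydroxy-6-[(8Z,10R)-10-(tert-butyldimethylsilyloxy)pentadec-8-enyl]benzoate | CCCCC[C@H](/C=C\CCCCCCCc1cc(O)cc(O)c1C(=O)OC)O[Si](C)(C)C(C)(C)C | intermediate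
15 | 2,4-dihydroxy-6-[(8Z,10R)-10-(tert-butyldimethylsilyloxy)pentadec-8-enyl]benzoic acid | CCCCC[C@H](/C=C\CCCCCCCc1cc(O)cc(O)c1C(=O)O)O[Si](C)(C)C(C)(C)C | intermediate
16 | 5-[(8Z,10R)-10-(tert-butyldimethylsilyloxy)pentadec-8-enyl]benzene-1,3-diol | CCCCC[C@H](/C=C\CCCCCCCc1cc(O)cc(O)c1)O[Si](C)(C)C(C)(C)C | intermediate
17 | 5-[(8Z,10R)-10-hydroxypentadec-8-enyl]benzene-1,3-diol | CCCCC[C@H](/C=C\CCCCCCCc1cc(O)cc(O)c1)O | intermediate
18 | 5-[(8Z,10R)-10-acetoxypentadec-8-enyl]-1,3-phenylene diacetate | CCCCC[C@H](/C=C\CCCCCCCc1cc(OC(C)=O)cc(OC(C)=O)c1)OC(C)=O | intermediate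
19 | (6R,7Z)-15-(3,5-dihydroxyphenyl)pentadec-7-en-6-yl acetate | CCCCC[C@H](/C=C\CCCCCCCc1cc(O)cc(O)c1)OC(C)=O | target

**Summary**

Total step count: 11.
Longest linear sequence: 9 steps (1 → 2 → 4 → 9 → 12 → 14 → 16 → 17 → 18 → 19; the branch from 5 through 6 and 7 is equally long).

Steps most likely to fail:

1. Step 6. Proton transfer from the α-methylene of ester 9 to the strongly basic trianion may compete with addition, and the acidic product may quench unreacted trianion, so conversion may stay low. Fallback: setting out from 9, the ester is converted with N,O-dimethylhydroxylamine hydrochloride and iPrMgCl (THF, −20 °C) into the Weinreb amide (9Z,11R)-11-(tert-butyldimethylsilyloxy)-N-methoxy-N-methylhexadec-9-enamide F1. Its adduct with trianion 11 should persist as a chelated tetrahedral intermediate until acidic work-up, so only a slight excess of 11 is needed. The path comes back to the route at 12.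

2. Step 7. Ring closure may partition towards C6→C1 Claisen cyclisation or lactonisation to the pyranone, or the ester may be hydrolysed before the ring closes. Fallback: the closure is run on the free acid, where a carboxylate cannot act as a Claisen acceptor. Setting out from 9, acylation of dilithiated pentane-2,4-dione (LDA, THF) should give (14Z,16R)-16-(tert-butyldimethylsilyloxy)henicos-14-ene-2,4,6-trione F2. Its trianion, formed kinetically at the methyl terminus with LDA, is carboxylated with CO2 to (15Z,17R)-17-(tert-butyldimethylsilyloxy)-3,5,7-trioxodocos-15-enoic acid F3. In aqueous acetate buffer (pH about 5) F3 should close by the same C2→C7 aldol, and the path comes back to the route at 15, which is decarboxylated to 16 as in step 8.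

3. Step 5. The basic ylide may enolise the α-silyloxy aldehyde and erode its configurational purity, and Z selectivity may be incomplete. Fallback: setting out from 2, Z-selective cross-metathesis with commercial methyl dec-9-enoate, using a molybdenum monoaryloxide pyrrolide alkylidene catalyst under reduced pressure to remove ethene, should give the Z-alkene without any aldehyde or base. No new intermediate arises on this path (F0), and it comes back to the route at 9.

**Further compounds**

F1 | step 6 | (9Z,11R)-11-(tert-butyldimethylsilyloxy)-N-methoxy-N-methylhexadec-9-enamide | CCCCC[C@H](/C=C\CCCCCCCC(=O)N(C)OC)O[Si](C)(C)C(C)(C)C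
F2 | step 7 | (14Z,16R)-16-(tert-butyldimethylsilyloxy)henicos-14-ene-2,4,6-trione | CCCCC[C@H](/C=C\CCCCCCCC(=O)CC(=O)CC(C)=O)O[Si](C)(C)C(C)(C)C
F3 | step 7 | (15Z,17R)-17-(tert-butyldimethylsilyloxy)-3,5,7-trioxodocos-15-enoic acid | CCCCC[C@H](/C=C\CCCCCCCC(=O)CC(=O)CC(=O)CC(=O)O)O[Si](C)(C)C(C)(C)C
F0 | step 5 | none | none
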